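**Retrosynthetic overview**

1. Xenicane numbering is used: C1 and C19 are the formyl carbons on C11a and C11, C4a carries the side chain, C5 is the carbinol carbon, C4 the side-chain methine, C3 the acetoxymethyl carbon. Ring A is the cyclononadiene, ring B a temporary tetrahydrofuran (C1–O–C19 bis-acetal), ring C a temporary γ-lactone (C3(=O)–O–C5).
2. Target 26 ⇐ hydrolysis of ring B ⇐ monoacetate 25 ⇐ reductive opening of ring C in 23 ⇐ prenyl-copper addition to the α-methylene lactone 20, with C4 set by equilibration.
3. Key disconnection: the C4a–C5 bond of 20 ⇐ bromo aldehyde 17, by an intramolecular chromium-mediated allylation/lactonisation that closes rings A and C together and sets C4a and C5. It is possible because O–C5–C4a–C4–C3 is a 1,4-dioxygenated chain, that is a γ-lactone whose β,γ-bond is C4a–C5, and because the 1,4-dialdehyde C1–C11a–C11–C19 can be tied as ring B, which holds both reacting arms on the adjacent atoms C11a and C11.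
4. 17 ⇐ three-component coupling of the menthyloxybutenolide 6 (bought stereocentre, C1), 2-lithio-1,3-dithiane (C4a) and aldehyde 5 (C5–C10, from alkyne 1), then C4/C3/C12 from methyl propiolate. The stereochemical relay is C1 → C11a → C4a and C5, then C4 by thermodynamic control; C1 is erased at the end.
5. Ring order: ring B (present in 6) → rings A and C in one step (step 11) → ring C opened (step 13) → ring B opened (step 15).

Key step: step 11

Assumption: (5R)-5-(l-menthyloxy)furan-2(5H)-one (6) is taken as a purchasable single diastereomer.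
Remark: the acetal carbon C19 of 11–25 is an anomeric mixture of no consequence (it ends as a formyl group); the SMILES leave it undefined.

**Route**

Step 1
Reactants: 1 tert-butyl(but-3-yn-1-yloxy)dimethylsilane
Product: 4 (E)-6-(tert-butyldimethylsilyloxy)-4-methylhex-3-en-1-ol, via alkenyldimethylalane 2 (not isolated), via lithium alkenylalanate 3 (not isolated)
Conditions: AlMe3, Cp2ZrCl2 (cat.), CH2Cl2, 0 °C to rt; n-BuLi, −78 °C; oxirane, THF, −78 °C to rt; aq. potassium sodium tartrate
Reagents that add atoms: trimethylaluminium C[Al](C)C; oxirane C1CO1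
Why: Zirconium-catalysed syn-carboalumination of the terminal alkyne (Negishi carboalumination) puts methyl and aluminium cis, and the derived alanate opens oxirane with retention at the alkenyl carbon, so the E geometry of the later C7=C8 bond is fixed by the syn addition.

Step 2
Reactants: 4 (E)-6-(tert-butyldimethylsilyloxy)-4-methylhex-3-en-1-ol
Product: 5 (E)-6-(tert-butyldimethylsilyloxy)-4-methylhex-3-enal
Conditions: Dess–Martin periodinane, NaHCO3, CH2Cl2, 0 °C
Reagents that add atoms: none
Why: Dess–Martin oxidation under buffered, non-basic conditions should give the β,γ-unsaturated aldehyde without moving the double bond into conjugation; no stereocentre is involved and 5 is used at once.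

Step 3
Reactants: 6 (5R)-5-(l-menthyloxy)furan-2(5H)-one; 5 (E)-6-(tert-butyldimethylsilyloxy)-4-methylhex-3-enal
Product: 8 aldol adduct (dithianyl lactone with the hydroxyalkyl chain at C11), via lithium lactone enolate 7 (not isolated)
Conditions: 1,3-dithiane, n-BuLi, THF, −30 °C; 6, THF/DMPU, −78 °C; then 5, −78 °C; aq. NH4Cl
Reagents that add atoms: 1,3-dithiane C1CSCSC1
Why: Tandem Michael addition/aldol reaction on a γ-alkoxybutenolide: the dithiane anion adds to the β-carbon anti to the menthyloxy group at C1, which sets C11a, and the enolate adds to 5 anti to the new C11a substituent; the centres at C11 and at the carbinol carbon are mixtures without consequence because both become sp2 in step 4.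

Step 4
Reactants: 8 aldol adduct
Product: 10 (E)-alkylidene lactone, via mesylate 9 (not isolated)
Conditions: MsCl, Et3N, CH2Cl2, 0 °C; then DBU, 0 °C
Reagents that add atoms: none
Why: Mesylation and E1cB elimination complete an aldol condensation and should give the E-alkylidene lactone (C9 cis to C11a), the isomer favoured by the elimination and by thermodynamics.

Step 5
Reactants: 10 (E)-alkylidene lactone
Product: 12 ring B bis-acetal (methyl acetal at C19), via lactol 11 (not isolated)
Conditions: i-Bu2AlH, CH2Cl2, −78 °C; aq. potassium sodium tartrate; then MeOH, PPTS (cat.), 0 °C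
Reagents that add atoms: methanol CO
Why: Half-reduction of the lactone at low temperature gives the lactol, and acid-catalysed exchange through the allyl-stabilised oxocarbenium ion gives the mixed methyl acetal; C19 forms as an anomeric mixture that does not matter, and the less easily ionised menthyl acetal at C1 is kept.

Step 6
Reactants: 12 ring B bis-acetal dithiane
Product: 13 C4a aldehyde
Conditions: MeI, CaCO3, MeCN/H2O (9:1), 45 °C
Reagents that add atoms: water O
Why: Alkylative hydrolysis of the dithiane (S-methylation, then hydrolysis of the sulfonium salt) runs under buffered neutral conditions that spare acetals, silyl ether and alkenes, and C11a stays trans to the menthyloxy group, which is also its more stable position.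

Step 7
Reactants: 13 C4a aldehyde
Product: 14 allylic alcohol (Morita–Baylis–Hillman-type adduct, carbinol epimers)
Conditions: methyl propiolate, i-Bu2AlH, N-methylmorpholine N-oxide, THF, 0 °C; then 13, 0 °C to rt
Reagents that add atoms: methyl propiolate C#CC(=O)OC
Why: Hydroalumination of methyl propiolate gives an α-aluminated acrylate that adds to the aldehyde (vinylalumination, a non-basic equivalent of the Morita–Baylis–Hillman reaction), so the epimerisable aldehyde meets no amine base; the new carbinol centre is a mixture that is erased in step 8.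

Step 8
Reactants: 14 allylic alcohol
Product: 15 (Z)-2-(bromomethyl)enoate
Conditions: NBS, Me2S, CH2Cl2, −20 to 0 °C
Reagents that add atoms: N-bromosuccinimide O=C1CCC(=O)N1Br
Why: Corey–Kim activation of the alcohol and SN2′ attack of bromide at the methylene terminus give the rearranged primary allylic bromide as the more stable Z isomer (C11a cis to CH2Br, trans to the ester), the usual outcome for Morita–Baylis–Hillman alcohols.

Step 9
Reactants: 15 (Z)-2-(bromomethyl)enoate silyl ether
Product: 16 bromo alcohol
Conditions: HF·pyridine, pyridine, THF, 0 °C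
Reagents that add atoms: none
Why: Pyridine-buffered fluoride desilylation should cleave the primary silyl ether without displacing the allylic bromide or hydrolysing ring B.

Step 10
Reactants: 16 bromo alcohol
Product: 17 bromo aldehyde
Conditions: Dess–Martin periodinane, NaHCO3, CH2Cl2, 0 °C
Reagents that add atoms: none
Why: Dess–Martin oxidation of the primary alcohol under buffered conditions should give the β,γ-unsaturated aldehyde in the presence of the allylic bromide; 17 is used at once.

Step 11
Reactants: 17 bromo aldehyde
Product: 20 tricyclic α-methylene lactone (rings A, B and C), via allylchromium dichloride 18 (not isolated), via chromium alkoxide 19 (not isolated)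
Conditions: CrCl2 (8 equiv), THF, 2 mM (syringe-pump addition of 17), 25 °C; aq. NH4Cl
Reagents that add atoms: none
Why: Two equivalents of divalent chromium reduce the allylic bromide to the σ-allylchromium species 18, whose γ-carbon C4a adds to the aldehyde carbon C5 through a closed six-membered chair transition state, and the chromium alkoxide 19 then acylates itself on the neighbouring methyl ester. The closest known reaction type is the Barbier-type Nozaki–Hiyama–Kishi allylation of aldehydes with 2-(bromomethyl)acrylates to α-methylene-γ-butyrolactones, in its intramolecular form used for medium and large carbocycles. Ring A closes by 9-exo-trig attack of the allyl γ-terminus on the tethered aldehyde (C4a–C5 bond), and ring C by 5-exo-trig acyl substitution of the C5 alkoxide on the ester. C4a is controlled by C11a: A(1,3) strain with the cis CH2Cr group holds H-11a in the alkene plane, and the aldehyde, tethered through C11, arrives on the face of C11 and opposite to the acetal carbon C1, so H-4a ends anti to H-11a. C5 is controlled by the Z geometry of the allyl unit, fixed by the ester, which places C11a axial and the aldehyde chain equatorial in the chair and gives the syn adduct, that is the cis-fused lactone. The step needs addition to the aldehyde in the presence of ester and acetals, secured by the chemoselectivity of organochromium reagents, and ring closure over oligomerisation, secured by high dilution and by ring B, which holds the two arms on the adjacent atoms C11a and C11 with the C9-to-C5 chain cis to C11a across C11=C10.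

Step 12
Reactants: 20 tricyclic α-methylene lactone
Product: 23 lactone with the complete side chain (C4 chain trans to C11a), via silyl ketene acetal 21 (not isolated), via C4 epimer mixture 22 (not isolated)
Conditions: prenylMgCl, CuBr·SMe2, Me3SiCl, THF, −78 °C; aq. NH4Cl; then DBU, toluene, 80 °C
Reagents that add atoms: prenylmagnesium chloride CC(C)=CC[Mg]Cl
Why: Copper-mediated conjugate addition of the prenyl group through its primary terminus to the exo-methylene lactone (Michael addition of an allylic copper reagent, trapped as silyl ketene acetal) completes the side chain, and base equilibration of the epimerisable C4 should place the chain trans to C11a on the convex face of the cis-fused lactone, the configuration of the target.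

Step 13
Reactants: 23 lactone with the complete side chain
Product: 24 C3/C5 diol
Conditions: LiAlH4, THF, 0 °C
Reagents that add atoms: none
Why: Hydride reduction of the lactone gives the 1,4-diol while ring B and the alkenes are inert and no stereocentre is touched.

Step 14
Reactants: 24 C3/C5 diol
Product: 25 C3 monoacetate
Conditions: AcCl, 2,4,6-collidine, CH2Cl2, −78 °C
Reagents that add atoms: acetyl chloride CC(Cl)=O
Why: Low-temperature acylation with AcCl and the hindered base collidine should be selective for the primary C3 hydroxyl over the secondary C5 hydroxyl (kinetically selective acetylation).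

Step 15
Reactants: 25 C3 monoacetate
Product: 26 target, (2S)-2-[(1R,2S,4E,7E,9R)-8,9-diformyl-2-hydroxy-4-methylcyclonona-4,7-dien-1-yl]-6-methylhept-5-en-1-yl acetate
Conditions: aq. HCl (0.2 M), THF, 0 °C to rt
Reagents that add atoms: water O
Why: Acid hydrolysis of the cyclic bis-acetal starts at the allylic C19 acetal and, after ring opening, the C1 hemiacetal loses menthol, which frees both formyl groups; C11a should keep its configuration because the substituents at C4a and C11a are already trans, and the C5 hydroxyl, trans to C1, cannot close a lactol.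

**Compound list**

1 | tert-butyl(but-3-yn-1-yloxy)dimethylsilane | C#CCCO[Si](C)(C)C(C)(C)C | starting material
2 | (E)-[4-(tert-butyldimethylsilyloxy)-2-methylbut-1-enyl]dimethylalane | C[Al](C)/C=C(\C)CCO[Si](C)(C)C(C)(C)C | intermediate
3 | lithium butyl[(E)-4-(tert-butyldimethylsilyloxy)-2-methylbut-1-enyl]dimethylalanate | [Li+].CCCC[Al-](C)(C)/C=C(\C)CCO[Si](C)(C)C(C)(C)C | intermediate
4 | (E)-6-(tert-butyldimethylsilyloxy)-4-methylhex-3-en-1-ol | OCC/C=C(\C)CCO[Si](C)(C)C(C)(C)C | intermediate
5 | (E)-6-(tert-butyldimethylsilyloxy)-4-methylhex-3-enal | O=CC/C=C(\C)CCO[Si](C)(C)C(C)(C)C | intermediate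
6 | (5R)-5-[(1R,2S,5R)-menthyloxy]furan-2(5H)-one | O=C1C=C[C@H](O[C@@H]2C[C@H](C)CC[C@H]2C(C)C)O1 | starting material
7 | lithium enolate of (4R,5R)-4-(1,3-dithian-2-yl)-5-menthyloxydihydrofuran-2(3H)-one (dithianyl trans to menthyloxy) | [Li]OC1=C[C@@H](C2SCCCS2)[C@H](O[C@@H]3C[C@H](C)CC[C@H]3C(C)C)O1 | intermediate
8 | aldol adduct: the lactone of 7 carrying at C11, trans to the dithianyl group, the (E)-6-(tert-butyldimethylsilyloxy)-1-hydroxy-4-methylhex-3-enyl group (carbinol epimers) | O=C1[C@H](C(O)C/C=C(\C)CCO[Si](C)(C)C(C)(C)C)[C@@H](C2SCCCS2)[C@H](O[C@@H]3C[C@H](C)CC[C@H]3C(C)C)O1 | intermediate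
9 | methanesulfonate of 8 | O=C1[C@H](C(OS(C)(=O)=O)C/C=C(\C)CCO[Si](C)(C)C(C)(C)C)[C@@H](C2SCCCS2)[C@H](O[C@@H]3C[C@H](C)CC[C@H]3C(C)C)O1 | intermediate
10 | (E)-alkylidene lactone: 4-(1,3-dithian-2-yl)-3-[(E)-6-(tert-butyldimethylsilyloxy)-4-methylhex-3-enylidene]-5-menthyloxydihydrofuran-2(3H)-one, 4,5-trans | O=C1/C(=C/C/C=C(\C)CCO[Si](C)(C)C(C)(C)C)[C@@H](C2SCCCS2)[C@H](O[C@@H]3C[C@H](C)CC[C@H]3C(C)C)O1 | intermediate
11 | lactol of 10 (hydroxyl at C19, anomers) | OC1/C(=C/C/C=C(\C)CCO[Si](C)(C)C(C)(C)C)[C@@H](C2SCCCS2)[C@H](O[C@@H]3C[C@H](C)CC[C@H]3C(C)C)O1 | intermediate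
12 | ring B bis-acetal: 2-methoxy-5-menthyloxytetrahydrofuran with the E-alkylidene chain at C11 and the dithianyl group at C11a trans to menthyloxy | COC1/C(=C/C/C=C(\C)CCO[Si](C)(C)C(C)(C)C)[C@@H](C2SCCCS2)[C@H](O[C@@H]3C[C@H](C)CC[C@H]3C(C)C)O1 | intermediate
13 | C4a aldehyde: as 12 with a formyl group in place of the dithianyl group | COC1/C(=C/C/C=C(\C)CCO[Si](C)(C)C(C)(C)C)[C@@H](C=O)[C@H](O[C@@H]2C[C@H](C)CC[C@H]2C(C)C)O1 | intermediate
14 | allylic alcohol: as 12 with a 1-hydroxy-2-(methoxycarbonyl)prop-2-enyl group at C11a (carbinol epimers) | COC1/C(=C/C/C=C(\C)CCO[Si](C)(C)C(C)(C)C)[C@@H](C(O)C(=C)C(=O)OC)[C@H](O[C@@H]2C[C@H](C)CC[C@H]2C(C)C)O1 | intermediate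
15 | methyl (Z)-2-(bromomethyl)prop-2-enoate carrying ring B at its 3-position (C11a cis to CH2Br), silyl ether | COC1/C(=C/C/C=C(\C)CCO[Si](C)(C)C(C)(C)C)[C@@H](/C=C(\CBr)C(=O)OC)[C@H](O[C@@H]2C[C@H](C)CC[C@H]2C(C)C)O1 | intermediate
16 | bromo alcohol: 15 with the free C5 hydroxyl | COC1/C(=C/C/C=C(\C)CCO)[C@@H](/C=C(\CBr)C(=O)OC)[C@H](O[C@@H]2C[C@H](C)CC[C@H]2C(C)C)O1 | intermediate
17 | bromo aldehyde: 16 oxidised to the C5 aldehyde | COC1/C(=C/C/C=C(\C)CC=O)[C@@H](/C=C(\CBr)C(=O)OC)[C@H](O[C@@H]2C[C@H](C)CC[C@H]2C(C)C)O1 | intermediate
18 | allylchromium dichloride from 17 | COC1/C(=C/C/C=C(\C)CC=O)[C@@H](/C=C(\C[Cr](Cl)Cl)C(=O)OC)[C@H](O[C@@H]2C[C@H](C)CC[C@H]2C(C)C)O1 | intermediate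
19 | chromium alkoxide of the ring A hydroxy ester (C5–O–CrCl2, acrylate at C4a) | C=C(C(=O)OC)[C@H]1[C@@H](O[Cr](Cl)Cl)C/C(C)=C/C/C=C2/C(OC)O[C@@H](O[C@@H]3C[C@H](C)CC[C@H]3C(C)C)[C@H]12 | intermediate
20 | tricyclic α-methylene lactone: ring A cis-fused at C4a–C5 to the α-methylene-γ-lactone ring C and fused at C11–C11a to ring B; H-4a anti to H-11a | C=C1C(=O)O[C@H]2C/C(C)=C/C/C=C3/C(OC)O[C@@H](O[C@@H]4C[C@H](C)CC[C@H]4C(C)C)[C@@H]3[C@@H]12 | intermediate
21 | trimethylsilyl ketene acetal of the prenyl adduct | CC(C)=CCCC1=C(O[Si](C)(C)C)O[C@H]2C/C(C)=C/C/C=C3/C(OC)O[C@@H](O[C@@H]4C[C@H](C)CC[C@H]4C(C)C)[C@@H]3[C@@H]12 | intermediate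
22 | α-(4-methylpent-3-enyl) lactone, mixture of C4 epimers | CC(C)=CCCC1C(=O)O[C@H]2C/C(C)=C/C/C=C3/C(OC)O[C@@H](O[C@@H]4C[C@H](C)CC[C@H]4C(C)C)[C@@H]3[C@@H]12 | intermediate
23 | α-(4-methylpent-3-enyl) lactone with the C4 chain trans to C11a | CC(C)=CCC[C@@H]1C(=O)O[C@H]2C/C(C)=C/C/C=C3/C(OC)O[C@@H](O[C@@H]4C[C@H](C)CC[C@H]4C(C)C)[C@@H]3[C@@H]12 | intermediate
24 | C3/C5 diol with ring B intact | CC(C)=CCC[C@H](CO)[C@H]1[C@@H](O)C/C(C)=C/C/C=C2/C(OC)O[C@@H](O[C@@H]3C[C@H](C)CC[C@H]3C(C)C)[C@H]12 | intermediate
25 | C3 monoacetate with ring B intact | CC(C)=CCC[C@H](COC(C)=O)[C@H]1[C@@H](O)C/C(C)=C/C/C=C2/C(OC)O[C@@H](O[C@@H]3C[C@H](C)CC[C@H]3C(C)C)[C@H]12 | intermediate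
26 | (2S)-2-[(1R,2S,4E,7E,9R)-8,9-diformyl-2-hydroxy-4-methylcyclonona-4,7-dien-1-yl]-6-methylhept-5-en-1-yl acetate | CC(=O)OC[C@@H](CCC=C(C)C)[C@H]1[C@@H](O)C/C(C)=C/C/C=C(/C=O)[C@@H]1C=O | target

**Step count and risks**

Total step count: 15. Longest linear sequence: 15 steps (1 → 26; building block 6 enters at step 3).

Steps most likely to fail:

1. Step 11. The strain of the E-cyclononene may slow ring closure so much that intermolecular allylation (oligomerisation) and reductive loss of the allylic bromide take over, or the forming ring may prevent the chair transition state so that facial selectivity at C5 erodes. The fallback replaces the organochromium species made in the presence of the aldehyde by an isolable allylboronate that can react only through a tight cyclic transition state. It sets out from 16. Borylation of the allylic bromide with B2pin2 under Pd2(dba)3 catalysis (through the π-allylpalladium intermediate, boron at the less hindered terminus) should give the methyl (E)-2-[(pinacolatoboryl)methyl]enoate alcohol F1. Dess–Martin oxidation should give the boronate aldehyde F2, which is stable at room temperature because 2-(alkoxycarbonyl)allylboronates are deactivated. Heating F2 in dilute toluene (2 mM, 90 °C) should effect intramolecular allylboration through the same chair arrangement, followed by lactonisation, and the route is rejoined at 20.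

2. Step 3. Proton transfer from the enolisable β,γ-unsaturated aldehyde 5 to the basic lithium enolate 7 may quench the enolate and move the double bond of 5 into conjugation instead of giving carbonyl addition. The fallback replaces the aldol condensation by an olefination with a weakly basic phosphonate anion. It sets out from 6. Conjugate addition of 2-lithio-1,3-dithiane with a proton quench should give (4R,5R)-4-(1,3-dithian-2-yl)-5-menthyloxydihydrofuran-2(3H)-one F3. LiN(i-Pr)2 and ClP(O)(OEt)2 should give the ketene acetal phosphate F4, which a second equivalent of LiN(i-Pr)2 rearranges (phosphoryl shift from O to C) to the α-(diethoxyphosphoryl) lactone F5. Horner–Wadsworth–Emmons reaction of F5 with 5 (LiCl, DBU, MeCN) should give the E-alkylidene lactone, and the route is rejoined at 10.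

3. Step 12. The prenyl copper reagent may couple through its tertiary terminus and give the reverse-prenyl side chain. The fallback builds the chain from a symmetrical allyl unit and a later olefin metathesis. It sets out from 20. Conjugate addition of allylMgBr/CuBr·SMe2/Me3SiCl followed by DBU equilibration should give the trans α-(but-3-enyl) lactone F6. Cross-metathesis of its terminal alkene with 2-methylbut-2-ene (second-generation Grubbs catalyst, RuCl2(=CHPh)(H2IMes)(PCy3)), with the trisubstituted ring alkenes as spectators, should give 23, where the route is rejoined.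

Further compounds
F1 | step 11 | allylboronate alcohol: 16 with CH2B(pin) in place of CH2Br | COC1/C(=C/C/C=C(\C)CCO)[C@@H](/C=C(\CB2OC(C)(C)C(C)(C)O2)C(=O)OC)[C@H](O[C@@H]3C[C@H](C)CC[C@H]3C(C)C)O1
F2 | step 11 | allylboronate aldehyde: 17 with CH2B(pin) in place of CH2Br | COC1/C(=C/C/C=C(\C)CC=O)[C@@H](/C=C(\CB2OC(C)(C)C(C)(C)O2)C(=O)OC)[C@H](O[C@@H]3C[C@H](C)CC[C@H]3C(C)C)O1
F3 | step 3 | (4R,5R)-4-(1,3-dithian-2-yl)-5-menthyloxydihydrofuran-2(3H)-one | O=C1C[C@@H](C2SCCCS2)[C@H](O[C@@H]3C[C@H](C)CC[C@H]3C(C)C)O1
F4 | step 3 | diethyl ketene acetal phosphate of F3 | CCOP(=O)(OCC)OC1=C[C@@H](C2SCCCS2)[C@H](O[C@@H]3C[C@H](C)CC[C@H]3C(C)C)O1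
F5 | step 3 | 3-(diethoxyphosphoryl) derivative of F3 | O=C1C(P(=O)(OCC)OCC)[C@@H](C2SCCCS2)[C@H](O[C@@H]3C[C@H](C)CC[C@H]3C(C)C)O1
F6 | step 12 | α-(but-3-enyl) lactone with the C4 chain trans to C11a | C=CCC[C@@H]1C(=O)O[C@H]2C/C(C)=C/C/C=C3/C(OC)O[C@@H](O[C@@H]4C[C@H](C)CC[C@H]4C(C)C)[C@@H]3[C@@H]12
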